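## Retrosynthetic overview

- The (3R)-isoflavan is reached by MOM removal from its bis-MOM ether. The C3–H of that ether comes from stereoretentive Tsuji–Wilkinson decarbonylation of a C3-quaternary chroman-3-carbaldehyde, made by oxidation of a 3-(hydroxymethyl)chroman.
- Feature: O1–C2–C3 of the pyran ring (ring C) is one CH2–O arm of a 3-aryl-3-benzyloxetane. The two CH2–O arms are enantiotopic and the ring A phenol oxygen (future O1) lies six atoms from either CH2. A chiral phosphoric acid therefore steers O1–C2 formation, closes ring C and sets quaternary C3, the unused arm remaining as CH2OH.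
- The oxetane comes from a 2-aryl-2-benzylpropane-1,3-diol, i.e. from a diethyl arylmalonate (ring B) C-benzylated by a ring A benzylic chloride (C3–C4 bond).
- Ring B: 2-bromo-5-methoxyphenol, 1,1-dimethylpropargyl ether, semi-hydrogenation, Claisen rearrangement (3'-prenyl), MOM, palladium-catalysed malonate arylation. Ring A: 2,4-dihydroxy-6-methoxybenzaldehyde, 4-O-MOM, 2-O-allyl, reduction, chlorination.
- Ring order: rings A and B are bought; the oxetane is closed first (step 12) and is then traded for ring C (step 14).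

Key step: step 14

Assumption 1: 2,4-dihydroxy-6-methoxybenzaldehyde is taken as a catalogue compound; were it not at hand, Vilsmeier–Haack formylation of 5-methoxyresorcinol would supply it.

Assumption 2: the sense of induction of the phosphoric acid on the phenol–oxetane cannot be predicted with confidence; the enantiomer of the acid that favours the (3R)-alcohol, as judged from a first run, is used.

Abbreviations: MOM = methoxymethyl; prenyl = 3-methylbut-2-en-1-yl; allyl = prop-2-en-1-yl; TRIP = 3,3'-bis(2,4,6-triisopropylphenyl)-1,1'-binaphthyl-2,2'-diyl hydrogen phosphate.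

## Route

Step 1
Reactants: 1 2-bromo-5-methoxyphenol; 2 3-chloro-3-methylbut-1-yne
Product: 3 1-bromo-4-methoxy-2-[(2-methylbut-3-yn-2-yl)oxy]benzene
Conditions: CuCl2·2H2O (1 mol%), DBU, MeCN, 0 °C
Reagents that add atoms: none
Why: Copper-catalysed propargylic etherification of a phenol with a tertiary propargylic chloride is the standard entry to 1,1-dimethylpropargyl aryl ethers and avoids the elimination seen under plain Williamson conditions.

Step 2
Reactants: 3 1-bromo-4-methoxy-2-[(2-methylbut-3-yn-2-yl)oxy]benzene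
Product: 4 1-bromo-4-methoxy-2-[(2-methylbut-3-en-2-yl)oxy]benzene
Conditions: H2 (1 atm), Lindlar catalyst (Pd/CaCO3, Pb(OAc)2-poisoned), quinoline, EtOAc, rt
Reagents that add atoms: none
Why: Lindlar semi-hydrogenation stops at the terminal alkene, and the poisoned catalyst should not hydrogenolyse the aryl bromide.

Step 3
Reactants: 4 1-bromo-4-methoxy-2-[(2-methylbut-3-en-2-yl)oxy]benzene
Product: 5 6-bromo-3-methoxy-2-prenylphenol
Conditions: N,N-diethylaniline, 130 °C
Reagents that add atoms: none
Why: The aromatic Claisen ([3,3]) rearrangement of a 1,1-dimethylallyl aryl ether delivers the allyl unit with transposition to the only free ortho carbon (the other carries bromine), giving the linear prenyl group between OH and OMe after tautomerisation.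

Step 4
Reactants: 5 6-bromo-3-methoxy-2-prenylphenol
Product: 6 1-bromo-4-methoxy-2-(methoxymethoxy)-3-prenylbenzene
Conditions: NaH, THF/DMF, 0 °C; MOMCl, 0 °C → rt
Reagents that add atoms: chloromethyl methyl ether (MOMCl), COCCl
Why: Williamson-type acetalisation of the sodium phenoxide masks the 2'-oxygen so that it can later neither quench organometallic steps nor open the oxetane.

Step 5
Reactants: 6 1-bromo-4-methoxy-2-(methoxymethoxy)-3-prenylbenzene; 7 diethyl malonate
Product: 8 diethyl 2-[4-methoxy-2-(methoxymethoxy)-3-prenylphenyl]propanedioate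
Conditions: Pd(OAc)2 (2 mol%), P(t-Bu)3·HBF4 (4 mol%), K3PO4, toluene, 70 °C
Reagents that add atoms: none
Why: Palladium-catalysed α-arylation of a malonate enolate with a bulky electron-rich monophosphine tolerates electron-rich ortho-substituted aryl bromides, and the remote prenyl alkene cannot reach the aryl–palladium centre for a Heck cyclisation.

Step 6
Reactants: 9 2,4-dihydroxy-6-methoxybenzaldehyde
Product: 10 2-hydroxy-6-methoxy-4-(methoxymethoxy)benzaldehyde
Conditions: MOMCl (1.05 equiv), K2CO3, acetone, 0 °C → rt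
Reagents that add atoms: chloromethyl methyl ether (MOMCl), COCCl
Why: O-Alkylation under mild base is selective for the 4-OH, which is the more acidic (para to the formyl group) and is not held in the hydrogen bond that ties the 2-OH to the carbonyl.

Step 7
Reactants: 10 2-hydroxy-6-methoxy-4-(methoxymethoxy)benzaldehyde
Product: 11 2-(allyloxy)-6-methoxy-4-(methoxymethoxy)benzaldehyde
Conditions: allyl bromide, K2CO3, DMF, 50 °C
Reagents that add atoms: allyl bromide, C=CCBr
Why: Williamson etherification of the chelated ortho-phenol installs an allyl group that survives hydride, organolithium and base and can later be removed under neutral palladium catalysis without touching MOM, prenyl or oxetane.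

Step 8
Reactants: 11 2-(allyloxy)-6-methoxy-4-(methoxymethoxy)benzaldehyde
Product: 12 [2-(allyloxy)-6-methoxy-4-(methoxymethoxy)phenyl]methanol
Conditions: NaBH4, MeOH/THF, 0 °C
Reagents that add atoms: none
Why: Borohydride reduction of the aldehyde gives the benzylic alcohol while the ethers, the acetal and the allyl group are inert.

Step 9
Reactants: 12 [2-(allyloxy)-6-methoxy-4-(methoxymethoxy)phenyl]methanol
Product: 14 2-(allyloxy)-6-methoxy-4-(methoxymethoxy)benzyl chloride, via benzylic mesylate 13 (not isolated)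
Conditions: MsCl, Et3N, CH2Cl2, −20 → 0 °C; cold NaHCO3 wash, solution used at once
Reagents that add atoms: methanesulfonyl chloride, CS(=O)(=O)Cl
Why: Sulfonylation followed by displacement of the highly activated mesylate by the chloride of the ammonium salt gives the benzylic chloride under basic, MOM-compatible conditions; it is kept cold and not stored because the trioxygenated ring makes it prone to ionisation.

Step 10
Reactants: 8 diethyl 2-[4-methoxy-2-(methoxymethoxy)-3-prenylphenyl]propanedioate; 14 2-(allyloxy)-6-methoxy-4-(methoxymethoxy)benzyl chloride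
Product: 15 diethyl 2-[2-(allyloxy)-6-methoxy-4-(methoxymethoxy)benzyl]-2-[4-methoxy-2-(methoxymethoxy)-3-prenylphenyl]propanedioate
Conditions: NaH, THF/DMF (4:1), 0 °C; then 14, NaI (10 mol%), 0 °C → rt
Reagents that add atoms: none
Why: C-Alkylation of the stabilised sodium enolate of the arylmalonate with a very reactive benzylic halide (iodide-assisted, Finkelstein) builds the quaternary carbon that becomes C3 together with the C3–C4 bond.

Step 11
Reactants: 15 diethyl 2-[2-(allyloxy)-6-methoxy-4-(methoxymethoxy)benzyl]-2-[4-methoxy-2-(methoxymethoxy)-3-prenylphenyl]propanedioate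
Product: 16 2-[2-(allyloxy)-6-methoxy-4-(methoxymethoxy)benzyl]-2-[4-methoxy-2-(methoxymethoxy)-3-prenylphenyl]propane-1,3-diol
Conditions: LiAlH4, THF, 0 °C → rt
Reagents that add atoms: none
Why: Hydride reduction of both esters of a non-enolisable malonate gives the 2,2-disubstituted propane-1,3-diol, and keeping the mixture cold limits retro-aldol loss of formaldehyde from the intermediate alkoxy aldehyde.

Step 12
Reactants: 16 2-[2-(allyloxy)-6-methoxy-4-(methoxymethoxy)benzyl]-2-[4-methoxy-2-(methoxymethoxy)-3-prenylphenyl]propane-1,3-diol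
Product: 18 3-[2-(allyloxy)-6-methoxy-4-(methoxymethoxy)benzyl]-3-[4-methoxy-2-(methoxymethoxy)-3-prenylphenyl]oxetane, via racemic monotosylate 17 (not isolated)
Conditions: n-BuLi (1.0 equiv), THF, 0 °C; TsCl (1.0 equiv), 0 °C; n-BuLi (1.1 equiv), 0 → 60 °C
Reagents that add atoms: p-toluenesulfonyl chloride, Cc1ccc(cc1)S(Cl)(=O)=O (its atoms stay in 17 only and leave again on ring closure)
Why: Monotosylation of the monolithium alkoxide followed by 4-exo-tet Williamson closure of the second alkoxide is the standard route from 2,2-disubstituted propane-1,3-diols to 3,3-disubstituted oxetanes, and because the two hydroxymethyl groups are equivalent the racemic tosylate converges on the achiral oxetane.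

Step 13
Reactants: 18 3-[2-(allyloxy)-6-methoxy-4-(methoxymethoxy)benzyl]-3-[4-methoxy-2-(methoxymethoxy)-3-prenylphenyl]oxetane
Product: 19 3-methoxy-5-(methoxymethoxy)-2-({3-[4-methoxy-2-(methoxymethoxy)-3-prenylphenyl]oxetan-3-yl}methyl)phenol
Conditions: Pd(PPh3)4 (5 mol%), morpholine, THF, rt; chromatography on Et3N-deactivated silica
Reagents that add atoms: none
Why: In this Tsuji–Trost-type deallylation zerovalent palladium ionises the aryl allyl ether to a π-allyl complex that morpholine traps, freeing the phenol under neutral conditions in which the oxetane should not open and the prenyl group, which has no allylic leaving group, is inert.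

Step 14
Reactants: 19 3-methoxy-5-(methoxymethoxy)-2-({3-[4-methoxy-2-(methoxymethoxy)-3-prenylphenyl]oxetan-3-yl}methyl)phenol
Product: 20 [(3R)-5-methoxy-7-(methoxymethoxy)-3-[4-methoxy-2-(methoxymethoxy)-3-prenylphenyl]-3,4-dihydro-2H-chromen-3-yl]methanol
Conditions: TRIP (10 mol%; enantiomer chosen for the (3R)-alcohol), toluene, 25–40 °C
Reagents that add atoms: none
Why: The phosphoric acid hydrogen-bonds to the oxetane oxygen through its P–OH while its P=O accepts the phenolic O–H, so the ring A phenol oxygen attacks one oxetane CH2 in an SN2 opening driven by release of the four-membered ring strain, forming O1–C2 and leaving the other arm as CH2OH. The closest known reaction type is the chiral-phosphoric-acid-catalysed intramolecular desymmetrisation of 3,3-disubstituted oxetanes by tethered oxygen nucleophiles. Ring C closes in a 6-exo-tet mode, the departing oxetane oxygen lying outside the new ring. C3 becomes a quaternary stereocentre whose configuration is fixed by which of the two enantiotopic CH2–O arms is attacked, and that choice is made by the 3,3'-aryl pocket of the acid. The step needs this group selectivity and also chemoselectivity for the phenol over the other oxygens: the 2'-oxygen of ring B and the 7-oxygen are MOM ethers and the second ortho oxygen of ring A is a methyl ether, so the only O–H able to engage the bifunctional catalyst is the one that gives the chroman, and a 5-exo opening to a dihydrobenzofuran is shut off.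

Step 15
Reactants: 20 [(3R)-5-methoxy-7-(methoxymethoxy)-3-[4-methoxy-2-(methoxymethoxy)-3-prenylphenyl]-3,4-dihydro-2H-chromen-3-yl]methanol
Product: 21 (3S)-5-methoxy-7-(methoxymethoxy)-3-[4-methoxy-2-(methoxymethoxy)-3-prenylphenyl]-3,4-dihydro-2H-chromene-3-carbaldehyde
Conditions: Dess–Martin periodinane, CH2Cl2, 0 °C → rt
Reagents that add atoms: none
Why: Dess–Martin oxidation of the neopentyl-type primary alcohol gives an aldehyde without α-hydrogen, which can neither epimerise nor eliminate the β-aryloxy group (the descriptor changes from R to S by priority only).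

Step 16
Reactants: 21 (3S)-5-methoxy-7-(methoxymethoxy)-3-[4-methoxy-2-(methoxymethoxy)-3-prenylphenyl]-3,4-dihydro-2H-chromene-3-carbaldehyde
Product: 22 (3R)-5-methoxy-7-(methoxymethoxy)-3-[4-methoxy-2-(methoxymethoxy)-3-prenylphenyl]-3,4-dihydro-2H-chromene
Conditions: RhCl(PPh3)3 (1.1 equiv), degassed xylene, 130 °C
Reagents that add atoms: none
Why: In the Tsuji–Wilkinson decarbonylation the formyl C–H adds oxidatively to monovalent rhodium, CO is extruded by alkyl migration and C–H reductive elimination follows, all at the metal, so H takes the place of CHO with retention at the benzylic quaternary carbon, as is known for α-aryl quaternary aldehydes; the carbonyl complex formed is inert, hence the stoichiometric charge.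

Step 17
Reactants: 22 (3R)-5-methoxy-7-(methoxymethoxy)-3-[4-methoxy-2-(methoxymethoxy)-3-prenylphenyl]-3,4-dihydro-2H-chromene
Product: 23 (3R)-3-(2-hydroxy-4-methoxy-3-prenylphenyl)-5-methoxy-3,4-dihydro-2H-chromen-7-ol (CNP0119532.1)
Conditions: 3 M aq. HCl, MeOH, rt → 40 °C
Reagents that add atoms: none
Why: Acid-catalysed acetal exchange with methanol removes both MOM groups as dimethoxymethane under conditions milder than those needed for cyclisation of the ortho-prenylphenol to a 2,2-dimethylchroman, and the non-acidic C3 stereocentre is untouched.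

## Compound list

1 | 2-bromo-5-methoxyphenol | COc1ccc(Br)c(O)c1 | starting material
2 | 3-chloro-3-methylbut-1-yne | CC(C)(Cl)C#C | starting material
3 | 1-bromo-4-methoxy-2-[(2-methylbut-3-yn-2-yl)oxy]benzene | COc1ccc(Br)c(OC(C)(C)C#C)c1 | intermediate
4 | 1-bromo-4-methoxy-2-[(2-methylbut-3-en-2-yl)oxy]benzene | COc1ccc(Br)c(OC(C)(C)C=C)c1 | intermediate
5 | 6-bromo-3-methoxy-2-(3-methylbut-2-en-1-yl)phenol | COc1ccc(Br)c(O)c1CC=C(C)C | intermediate
6 | 1-bromo-4-methoxy-2-(methoxymethoxy)-3-(3-methylbut-2-en-1-yl)benzene | COCOc1c(Br)ccc(OC)c1CC=C(C)C | intermediate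
7 | diethyl malonate | CCOC(=O)CC(=O)OCC | starting material
8 | diethyl 2-[4-methoxy-2-(methoxymethoxy)-3-(3-methylbut-2-en-1-yl)phenyl]propanedioate | CCOC(=O)C(C(=O)OCC)c1ccc(OC)c(CC=C(C)C)c1OCOC | intermediate
9 | 2,4-dihydroxy-6-methoxybenzaldehyde | COc1cc(O)cc(O)c1C=O | starting material
10 | 2-hydroxy-6-methoxy-4-(methoxymethoxy)benzaldehyde | COCOc1cc(O)c(C=O)c(OC)c1 | intermediate
11 | 2-methoxy-4-(methoxymethoxy)-6-(prop-2-en-1-yloxy)benzaldehyde | COCOc1cc(OCC=C)c(C=O)c(OC)c1 | intermediate
12 | [2-methoxy-4-(methoxymethoxy)-6-(prop-2-en-1-yloxy)phenyl]methanol | COCOc1cc(OCC=C)c(CO)c(OC)c1 | intermediate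
13 | [2-methoxy-4-(methoxymethoxy)-6-(prop-2-en-1-yloxy)phenyl]methyl methanesulfonate | COCOc1cc(OCC=C)c(COS(C)(=O)=O)c(OC)c1 | intermediate
14 | 2-(chloromethyl)-1-methoxy-5-(methoxymethoxy)-3-(prop-2-en-1-yloxy)benzene | COCOc1cc(OCC=C)c(CCl)c(OC)c1 | intermediate
15 | diethyl 2-{[2-methoxy-4-(methoxymethoxy)-6-(prop-2-en-1-yloxy)phenyl]methyl}-2-[4-methoxy-2-(methoxymethoxy)-3-(3-methylbut-2-en-1-yl)phenyl]propanedioate | CCOC(=O)C(Cc1c(OC)cc(OCOC)cc1OCC=C)(c1ccc(OC)c(CC=C(C)C)c1OCOC)C(=O)OCC | intermediate
16 | 2-{[2-methoxy-4-(methoxymethoxy)-6-(prop-2-en-1-yloxy)phenyl]methyl}-2-[4-methoxy-2-(methoxymethoxy)-3-(3-methylbut-2-en-1-yl)phenyl]propane-1,3-diol (achiral) | OCC(CO)(Cc1c(OC)cc(OCOC)cc1OCC=C)c1ccc(OC)c(CC=C(C)C)c1OCOC | intermediate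
17 | racemic 3-hydroxy-2-{[2-methoxy-4-(methoxymethoxy)-6-(prop-2-en-1-yloxy)phenyl]methyl}-2-[4-methoxy-2-(methoxymethoxy)-3-(3-methylbut-2-en-1-yl)phenyl]propyl 4-methylbenzenesulfonate | Cc1ccc(cc1)S(=O)(=O)OCC(CO)(Cc1c(OC)cc(OCOC)cc1OCC=C)c1ccc(OC)c(CC=C(C)C)c1OCOC | intermediate
18 | 3-{[2-methoxy-4-(methoxymethoxy)-6-(prop-2-en-1-yloxy)phenyl]methyl}-3-[4-methoxy-2-(methoxymethoxy)-3-(3-methylbut-2-en-1-yl)phenyl]oxetane (achiral) | C=CCOc1cc(OCOC)cc(OC)c1CC1(c2ccc(OC)c(CC=C(C)C)c2OCOC)COC1 | intermediate
19 | 3-methoxy-5-(methoxymethoxy)-2-({3-[4-methoxy-2-(methoxymethoxy)-3-(3-methylbut-2-en-1-yl)phenyl]oxetan-3-yl}methyl)phenol (achiral) | COc1cc(OCOC)cc(O)c1CC1(c2ccc(OC)c(CC=C(C)C)c2OCOC)COC1 | intermediate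
20 | [(3R)-5-methoxy-7-(methoxymethoxy)-3-[4-methoxy-2-(methoxymethoxy)-3-(3-methylbut-2-en-1-yl)phenyl]-3,4-dihydro-2H-chromen-3-yl]methanol | COc1cc(OCOC)cc2c1C[C@](CO)(c1ccc(OC)c(CC=C(C)C)c1OCOC)CO2 | intermediate
21 | (3S)-5-methoxy-7-(methoxymethoxy)-3-[4-methoxy-2-(methoxymethoxy)-3-(3-methylbut-2-en-1-yl)phenyl]-3,4-dihydro-2H-chromene-3-carbaldehyde | COc1cc(OCOC)cc2c1C[C@](C=O)(c1ccc(OC)c(CC=C(C)C)c1OCOC)CO2 | intermediate
22 | (3R)-5-methoxy-7-(methoxymethoxy)-3-[4-methoxy-2-(methoxymethoxy)-3-(3-methylbut-2-en-1-yl)phenyl]-3,4-dihydro-2H-chromene | COc1cc(OCOC)cc2c1C[C@H](c1ccc(OC)c(CC=C(C)C)c1OCOC)CO2 | intermediate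
23 | (3R)-3-[2-hydroxy-4-methoxy-3-(3-methylbut-2-en-1-yl)phenyl]-5-methoxy-3,4-dihydro-2H-chromen-7-ol | COc1cc(O)cc2c1C[C@H](c1ccc(OC)c(CC=C(C)C)c1O)CO2 | target

## Step count and risks

Total step count: 17. Longest linear sequence: 13 steps (steps 1–5, then 10–17); the ring A branch (steps 6–9) joins at step 10.

**Step 14 (oxetane desymmetrisation).** The acid may discriminate poorly between the two enantiotopic oxetane methylenes. Opening at the neopentyl-type CH2 may also be slow enough for acid-induced participation of the ring B MOM oxygen to compete. The fallback moves the desymmetrisation from the oxetane to the diol; it sets out from 16 and comes back at 20. Copper-catalysed desymmetrising monobenzoylation of 16 (CuCl2, chiral bis(oxazoline) ligand of the antipode that serves the required arm, BzCl, Et3N, THF, 0 °C) would give the (S)-configured allyl-protected diol monobenzoate F1. Deallylation as in step 13 (Pd(PPh3)4, morpholine) would give the phenol monobenzoate F2. Intramolecular Mitsunobu etherification (PPh3, DIAD, THF) of the phenol onto the free CH2OH would close ring C to the chroman-3-ylmethyl benzoate F3. Methanolysis (K2CO3, MeOH) would then deliver 20.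

**Step 16 (decarbonylation).** CO extrusion from the congested quaternary acyl–rhodium hydride may be slow at tolerable temperature. The tertiary benzylic alkyl–rhodium hydride may also leak into β-hydride or β-aryloxide elimination, or into Rh–C homolysis with erosion of configuration. The fallback sets C3–H by auxiliary-controlled alkylation instead of excision; it sets out from 8 (and uses 14) and comes back at 22.
- Saponification of 8 (KOH, aq. EtOH) would give the arylmalonic acid F4, which on warming at pH 4 would lose CO2 to the arylacetic acid F5.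
- Activation as the mixed pivalic anhydride F6 (PivCl, Et3N, THF, −20 °C) and N-acylation of lithiated (R)-4-benzyl-1,3-oxazolidin-2-one would give the arylacetyl imide F7.
- Evans alkylation of its sodium Z-enolate (NaN(SiMe3)2, THF, −78 °C) with 14, on the face anti to the benzyl group of the auxiliary, would give the (2R)-alkylated imide F8.
- LiBH4 (THF, MeOH, 0 °C) would release the (2R)-2,3-diarylpropan-1-ol F9, and Pd(PPh3)4/morpholine its free phenol F10.
- Mitsunobu ring closure (PPh3, DIAD, THF) would form O1–C2 and give 22.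

**Step 10 (quaternary C–C bond).** The 2,4,6-trioxygenated benzylic chloride may ionise and self-condense by Friedel–Crafts oligomerisation faster than the hindered tertiary enolate attacks, and O-alkylation of the enolate may compete. The fallback uses a storable electrophile of another class; it sets out from 12 and comes back at 15. The cold solution of 14 formed as in step 9 (through 13) would be quenched at once with NMe3 to give the crystalline benzyltrimethylammonium chloride F11. This salt would benzylate the sodium enolate of 8 in DMF at 60–80 °C with loss of trimethylamine to give 15.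

## Further compounds

F1 | step 14 | (2S)-3-hydroxy-2-{[2-methoxy-4-(methoxymethoxy)-6-(prop-2-en-1-yloxy)phenyl]methyl}-2-[4-methoxy-2-(methoxymethoxy)-3-(3-methylbut-2-en-1-yl)phenyl]propyl benzoate | C=CCOc1cc(OCOC)cc(OC)c1C[C@](COC(=O)c1ccccc1)(c1ccc(OC)c(CC=C(C)C)c1OCOC)CO
F2 | step 14 | (2S)-3-hydroxy-2-{[2-hydroxy-6-methoxy-4-(methoxymethoxy)phenyl]methyl}-2-[4-methoxy-2-(methoxymethoxy)-3-(3-methylbut-2-en-1-yl)phenyl]propyl benzoate | COc1cc(OCOC)cc(O)c1C[C@](COC(=O)c1ccccc1)(c1ccc(OC)c(CC=C(C)C)c1OCOC)CO
F3 | step 14 | [(3S)-5-methoxy-7-(methoxymethoxy)-3-[4-methoxy-2-(methoxymethoxy)-3-(3-methylbut-2-en-1-yl)phenyl]-3,4-dihydro-2H-chromen-3-yl]methyl benzoate | COc1cc(OCOC)cc2c1C[C@](COC(=O)c1ccccc1)(c1ccc(OC)c(CC=C(C)C)c1OCOC)CO2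
F4 | step 16 | 2-[4-methoxy-2-(methoxymethoxy)-3-(3-methylbut-2-en-1-yl)phenyl]propanedioic acid | OC(=O)C(C(O)=O)c1ccc(OC)c(CC=C(C)C)c1OCOC
F5 | step 16 | [4-methoxy-2-(methoxymethoxy)-3-(3-methylbut-2-en-1-yl)phenyl]acetic acid | OC(=O)Cc1ccc(OC)c(CC=C(C)C)c1OCOC
F6 | step 16 | [4-methoxy-2-(methoxymethoxy)-3-(3-methylbut-2-en-1-yl)phenyl]acetic 2,2-dimethylpropanoic anhydride | CC(C)(C)C(=O)OC(=O)Cc1ccc(OC)c(CC=C(C)C)c1OCOC
F7 | step 16 | (4R)-4-benzyl-3-{[4-methoxy-2-(methoxymethoxy)-3-(3-methylbut-2-en-1-yl)phenyl]acetyl}-1,3-oxazolidin-2-one | O=C(Cc1ccc(OC)c(CC=C(C)C)c1OCOC)N1[C@H](Cc2ccccc2)COC1=O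
F8 | step 16 | (4R)-4-benzyl-3-{(2R)-3-[2-methoxy-4-(methoxymethoxy)-6-(prop-2-en-1-yloxy)phenyl]-2-[4-methoxy-2-(methoxymethoxy)-3-(3-methylbut-2-en-1-yl)phenyl]propanoyl}-1,3-oxazolidin-2-one | O=C([C@H](Cc1c(OC)cc(OCOC)cc1OCC=C)c1ccc(OC)c(CC=C(C)C)c1OCOC)N1[C@H](Cc2ccccc2)COC1=O
F9 | step 16 | (2R)-3-[2-methoxy-4-(methoxymethoxy)-6-(prop-2-en-1-yloxy)phenyl]-2-[4-methoxy-2-(methoxymethoxy)-3-(3-methylbut-2-en-1-yl)phenyl]propan-1-ol | OC[C@H](Cc1c(OC)cc(OCOC)cc1OCC=C)c1ccc(OC)c(CC=C(C)C)c1OCOC
F10 | step 16 | 2-{(2R)-3-hydroxy-2-[4-methoxy-2-(methoxymethoxy)-3-(3-methylbut-2-en-1-yl)phenyl]propyl}-3-methoxy-5-(methoxymethoxy)phenol | OC[C@H](Cc1c(OC)cc(OCOC)cc1O)c1ccc(OC)c(CC=C(C)C)c1OCOC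
F11 | step 10 | {[2-methoxy-4-(methoxymethoxy)-6-(prop-2-en-1-yloxy)phenyl]methyl}trimethylammonium chloride | COCOc1cc(OCC=C)c(C[N+](C)(C)C)c(OC)c1.[Cl-]
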